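Its constants are invented; the run is a simulation.

1. Both flasks are read at 2.0 min. The quantity to follow is the fraction of electrophile left, and the part reacted is what remains of the whole.

| setting | maple | alder |
|---|---|---|
| electrophile | 0.050 M | 0.050 M |
| nucleophile | 0.0600 M | 0.0600 M |
| free base | 0.110 M | 0.0750 M |
| time | 2.0 min | 2.0 min |

    nucleophile + acid set free ⇌ protonated nucleophile, settled at all times (K1 = 1300 M⁻¹)
    2 electrophile → self-condensation product (k2 = 0.31 M⁻¹ s⁻¹)
    electrophile + nucleophile ⇌ acid set free + target (K3 = 0.92, k3 = 0.22 M⁻¹ s⁻¹)
    acid set free + free base ⇌ salt of the base (K4 = 2400 M⁻¹, k4 = 1.1 M⁻¹ s⁻¹)

- in percentages every species weighs as the electrophile in it: one self-condensation product counts as two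
- two of one species on the left: rate k times its square, two consumed each time
- run time (maple): 2.0 min

- part of the electrophile that has reacted at the end, maple
- part of the electrophile that has reacted at the end, alder
- what raising the concentration of free base from its lowest to its highest value here does to the part of the electrophile that has reacted (changes below 5 percentage points count as none) (it falls / it rises / no change)

2. Electrophile leaves by self-condensation and by attack on nucleophile. If [nucleophile] is held constant, the attack is pseudo-first-order with rate constant a. With self-condensation starting at 0.0310 s⁻¹ per electrophile and r being that figure over a, the fraction left at time t is 1/((1 + r)·exp(a·t) − r).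

3. The first way holds [nucleophile] at its charge, so a is 0.0132 s⁻¹, r is 2.35, and the fraction left is 7.16 %.

4. The second way counts the cost of each target. The equilibrium constant of protonation times charged [nucleophile] in alder is 78, far above one, so the acid set free sits on a second nucleophile and each target costs two. Emptying that acid into free base has a half-life near 10.9 min in alder and 7.45 min in maple, both longer than the run, so free base drops out of the reckoning.

5. The starting rates give the nucleophile route 0.426 of self-condensation, a share of 29.9 %. The working [nucleophile] is therefore the charge less two per expected target, 0.0301 M, about half of the charge. With r now 4.68, the fraction left at working nucleophile 12.7 % is larger than the first.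

6. The two ways part, and the first one cheats, since it holds [nucleophile] at the charge although each target uses up one nucleophile and protonation takes up a second. The second errs the opposite way early in the run, but it is the figure adopted here: 87.3 % reacted in both flasks.

7. The forecast gives 88.5 % for maple and 88.2 % for alder, with no change, somewhat above this reckoning, on the ground that “Released acid is held mostly on the nucleophile and reaches the base only slowly”.

8. The simulation gives 88.2 % for maple and 88.1 % for alder, a difference of 0.097 percentage points, so no change.

9. At the end of maple, protonated nucleophile stands at 0.0135 M, more than the 0.00350 M of salt of the base. A neighbour of alder is charged with 0.015 M of nucleophile. There the starting ratio is 0.106, the share 9.62 %, the working [nucleophile] 0.00538 M, and so, with r at 26.2, the fraction left comes to 19.4 %. That neighbour ends with 19 % of its electrophile left and target at 10.2 %.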